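**Strategy.** Everything rests on disconnecting the C10–C1 bond of the seven-membered ring B by a retro-Claisen ring contraction. The feature used is the O=C9–C10H2–C1 array of ring B sitting beside C5–C6: it corresponds to a C9=C10 enol ether tied through oxygen to C6, which is allylic to a C5=C1 alkene of ring A. In one thermal [3,3] shift the C10–C1 bond and the quaternary fusion carbon C1 are made, the chirality at C6 is handed on to C1, and a five-membered oxacycle is enlarged to carbocyclic ring B. The precursor is a (6R)-2-methylenetetrahydrofuran bearing the fully substituted, C2,C4-dioxygenated cyclopentenyl ring A.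

Key step: step 13

Remark on numbering: daucane numbering is used for every intermediate, monocyclic ones included. Ring A is C1 (methyl-bearing), C2 (oxygenated), C3, C4 (isopropyl carbinol), C5. Ring B is C5, C6, C7, C8 (methyl-bearing), C9 (carbonyl), C10, C1. α is the face of the C2 oxygen and β the face of the C1 methyl in the target. "Ring A unit" means the cyclopent-1-enyl group C5(attachment)=C1(CH3)–C2(α-OSiMe2t-Bu)–C3H2–C4(α-OSiEt3, β-isopropyl).
Assumption: both enantiomers of cis-4-acetoxycyclopent-2-en-1-ol can be bought; the (1R,4S) one is required.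

Step 1
Reactants: 1 (1R,4S)-cis-4-acetoxycyclopent-2-en-1-ol
Product: 2 (1S,4R)-cis-4-(tert-butyldimethylsilyloxy)cyclopent-2-en-1-yl acetate
Conditions: t-BuMe2SiCl, imidazole, DMF, rt
Reagents that add atoms: tert-butyldimethylsilyl chloride, CC(C)(C)[Si](C)(C)Cl
Why: Imidazole-promoted silylation of a secondary alcohol touches no stereocentre, so the carbinol carbon that becomes C2 keeps its configuration.

Step 2
Reactants: 2 (1S,4R)-cis-4-(tert-butyldimethylsilyloxy)cyclopent-2-en-1-yl acetate
Product: 3 (1S,4R)-cis-4-(tert-butyldimethylsilyloxy)cyclopent-2-en-1-ol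
Conditions: K2CO3 (cat.), MeOH, 0 °C to rt
Reagents that add atoms: none
Why: Base-catalysed transesterification with methanol removes the acetate and leaves the silyl ether and both stereocentres untouched.

Step 3
Reactants: 3 (1S,4R)-cis-4-(tert-butyldimethylsilyloxy)cyclopent-2-en-1-ol
Product: 4 (R)-4-(tert-butyldimethylsilyloxy)cyclopent-2-en-1-one
Conditions: MnO2, CH2Cl2, rt
Reagents that add atoms: none
Why: Allylic alcohol oxidation with MnO2 is neutral, so the base-sensitive β-silyloxy ketone should not eliminate.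

Step 4
Reactants: 4 (R)-4-(tert-butyldimethylsilyloxy)cyclopent-2-en-1-one
Product: 6 (R)-4-(tert-butyldimethylsilyloxy)-3-methylcyclopent-2-en-1-one, via trimethylsilyl enol ether 5 (not isolated)
Conditions: Me2CuLi (from MeLi, CuI), Me3SiCl, THF, −78 °C; crude enol ether, Pd(OAc)2 (10 mol %), O2 (1 atm), DMSO, rt
Reagents that add atoms: lithium dimethylcuprate, [Li+].C[Cu-]C
Why: Gilman cuprate conjugate addition anti to the silyloxy group with in situ O-silylation gives the enol ether regiospecifically, and aerobic Saegusa–Ito oxidation then restores the enone by β-hydride loss from the methyl-bearing carbon, erasing the transient methine centre while the silyloxy centre is untouched.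

Step 5
Reactants: 6 (R)-4-(tert-butyldimethylsilyloxy)-3-methylcyclopent-2-en-1-one
Product: 8 (R)-2-bromo-4-(tert-butyldimethylsilyloxy)-3-methylcyclopent-2-en-1-one, via dibromo ketone 7 (not isolated)
Conditions: Br2, CH2Cl2, 0 °C; then Et3N, 0 °C to rt
Reagents that add atoms: bromine, BrBr
Why: Bromine addition across the enone followed by amine-induced dehydrobromination through the acidic α-hydrogen is the standard α-bromination of enones, and Et3N at 0 °C should be too mild to expel the β-silyloxy group.

Step 6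
Reactants: 8 (R)-2-bromo-4-(tert-butyldimethylsilyloxy)-3-methylcyclopent-2-en-1-one; 9 isopropylmagnesium chloride
Product: 10 (1R,4R)-2-bromo-4-(tert-butyldimethylsilyloxy)-1-isopropyl-3-methylcyclopent-2-en-1-ol (hydroxyl cis to the silyloxy group)
Conditions: i-PrMgCl, anhydrous CeCl3, THF, −78 °C; aq. NH4Cl
Reagents that add atoms: isopropylmagnesium chloride (9), CC(C)[Mg]Cl
Why: Organocerium 1,2-addition suppresses enolisation, β-elimination and hydride transfer from the branched Grignard reagent, and attack on the carbonyl face anti to the silyloxy group sets C4 with its oxygen cis to the C2 oxygen.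

Step 7
Reactants: 10 (1R,4R)-2-bromo-4-(tert-butyldimethylsilyloxy)-1-isopropyl-3-methylcyclopent-2-en-1-ol
Product: 11 (1R,4R)-2-bromo-4-(tert-butyldimethylsilyloxy)-1-isopropyl-3-methyl-1-(triethylsilyloxy)cyclopent-2-ene (ring A unit with bromine on C5)
Conditions: Et3SiOTf, 2,6-lutidine, CH2Cl2, −78 to 0 °C
Reagents that add atoms: triethylsilyl trifluoromethanesulfonate, CC[Si](CC)(CC)OS(=O)(=O)C(F)(F)F
Why: Silyl triflate with 2,6-lutidine is the standard silylation of a hindered tertiary alcohol and removes the acidic proton before lithiation.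

Step 8
Reactants: 11 ring A vinyl bromide; 12 succinic anhydride
Product: 14 4-oxo-4-(ring A unit)butanoic acid (C6 keto acid), via cyclopentenyllithium 13 (not isolated)
Conditions: t-BuLi (2.1 equiv), Et2O, −78 °C; cannulated into succinic anhydride (3 equiv), THF, −78 °C; cold 0.5 M HCl to pH 4
Reagents that add atoms: succinic anhydride (12), O=C1CCC(=O)O1
Why: Bromine–lithium exchange gives a cyclopentenyllithium that cannot β-eliminate inside the five-membered ring, and its inverse addition to excess anhydride (acylation by anhydride opening) stops at the keto carboxylate because the carboxylate charge and the crowding at C5 disfavour a second addition.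

Step 9
Reactants: 14 4-oxo-4-(ring A unit)butanoic acid
Product: 15 methyl 4-oxo-4-(ring A unit)butanoate
Conditions: MeI, K2CO3, DMF, rt
Reagents that add atoms: iodomethane, CI
Why: SN2 O-alkylation of the carboxylate masks the acid, which would otherwise consume borane in the next step.

Step 10
Reactants: 15 methyl 4-oxo-4-(ring A unit)butanoate
Product: 17 (5R)-5-(ring A unit)dihydrofuran-2(3H)-one, the (6R)-γ-lactone, via hydroxy ester 16 (not isolated)
Conditions: (S)-2-methyl-CBS-oxazaborolidine (0.2 equiv), BH3·THF, THF, −20 °C; MeOH quench; then DBU (cat.), toluene, 50 °C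
Reagents that add atoms: none
Why: Corey–Bakshi–Shibata reduction with the (S)-catalyst, which treats the fully substituted cyclopentenyl group as the large substituent, should give the (6R)-carbinol under reagent control, and base-catalysed intramolecular transesterification closes the lactone with retention at C6 while avoiding acid that could ionise the doubly activated C6–O bond.

Step 11
Reactants: 17 (5R)-5-(ring A unit)dihydrofuran-2(3H)-one
Product: 19 (3S,5R)-3-methyl-5-(ring A unit)dihydrofuran-2(3H)-one (trans; 6R,8S), via lithium enolate 18 (not isolated)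
Conditions: LiN(i-Pr)2, THF, −78 °C; MeI, −78 to −40 °C
Reagents that add atoms: iodomethane, CI
Why: Kinetic lactone enolate alkylation should place the methyl trans to the bulky C6 substituent, and the C8 configuration is immaterial because C8 becomes sp2 in step 17.

Step 12
Reactants: 19 (3S,5R)-3-methyl-5-(ring A unit)dihydrofuran-2(3H)-one; 20 dimethyltitanocene Cp2TiMe2
Product: 21 (2R,4S)-4-methyl-5-methylene-2-(ring A unit)tetrahydrofuran (6R,8S; C9=C10 exocyclic enol ether)
Conditions: Cp2TiMe2 (2.5 equiv), toluene, pyridine (trace), 65 °C, dark; filtration through basic alumina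
Reagents that add atoms: dimethyltitanocene (20), C[Ti](C)(C1C=CC=C1)C1C=CC=C1
Why: Petasis methylenation proceeds through Cp2Ti=CH2 and an oxatitanacyclobutane under non-acidic conditions, so the lactone carbonyl becomes the exocyclic enol ether with C6 and C8 untouched.

Step 13
Reactants: 21 (2R,4S)-4-methyl-5-methylene-2-(ring A unit)tetrahydrofuran
Product: 22 2α-(tert-butyldimethylsilyloxy)-4α-(triethylsilyloxy)dauc-5-en-9-one (1β-methyl, 4β-isopropyl, 8S)
Conditions: degassed o-xylene, i-Pr2NEt (trace), base-washed sealed tube, 170 °C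
Reagents that add atoms: none
Why: A concerted suprafacial [3,3] (Claisen) shift over C10=C9–O–C6–C5=C1 forms C10–C1 as the allylic C6–O bond breaks, and formation of the C9 carbonyl makes it irreversible. The closest known reaction type is the thermal Claisen ring expansion of 2-methylene-5-alkenyltetrahydrofurans to cyclohept-4-enones, applied here to a tetrasubstituted ring-alkene terminus. Ring B arises by ring enlargement, not by an exo- or endo-mode cyclisation: the shift expels the oxygen from the five-membered heterocycle and inserts C10 and C1, the C7–C8 tether forcing a boat-like, bicyclo[3.2.1]-type transition state. The new quaternary centre C1 is controlled by the (6R) centre: only the rotamer with C7 syn to C1 can give a cis C5=C6 bond inside a seven-membered ring, and in it the C6–O bond, and hence C10, lies on the α face, so C10 enters cis to the C2 and C4 oxygens and the methyl becomes β. The step needs complete 1,3-chirality transfer, secured by that ring constraint, and survival of the exocyclic enol ether until it rearranges, secured by amine additive, base-washed glass and a non-polar solvent. The electron-rich tetrasubstituted alkene weakens the allylic C6–O bond and should offset the steric cost of building a quaternary carbon next to the C2 silyloxy group.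

Step 14
Reactants: 22 2α-(tert-butyldimethylsilyloxy)-4α-(triethylsilyloxy)dauc-5-en-9-one
Product: 23 2α,4α-dihydroxydauc-5-en-9-one
Conditions: Bu4NF, THF, rt to 45 °C
Reagents that add atoms: none
Why: Fluoride-driven cleavage of both silyl ethers avoids having to distinguish them, and only C8, whose configuration does not matter, could epimerise.

Step 15
Reactants: 23 2α,4α-dihydroxydauc-5-en-9-one
Product: 24 2α-acetoxy-4α-hydroxydauc-5-en-9-one
Conditions: Ac2O, pyridine, DMAP (cat.), CH2Cl2, 0 °C to rt
Reagents that add atoms: acetic anhydride, CC(=O)OC(C)=O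
Why: DMAP-catalysed acylation takes the secondary C2 hydroxyl and not the hindered tertiary C4 hydroxyl, so the C2 acetate of the target is installed early and the C4 hydroxyl stays free to direct the next step.

Step 16
Reactants: 24 2α-acetoxy-4α-hydroxydauc-5-en-9-one
Product: 25 2α-acetoxy-4α-hydroxy-5αH-daucan-9-one (trans-fused)
Conditions: H2 (1 atm), [Ir(cod)(PCy3)(py)]PF6 (5–10 mol %), CH2Cl2, rt
Reagents that add atoms: none
Why: Hydroxyl-directed homogeneous hydrogenation binds the cationic iridium centre to the α-oriented C4 hydroxyl and delivers both hydrogens to the α face of the trisubstituted C5=C6 bond, which sets C5–H α and thus the trans ring fusion.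

Step 17
Reactants: 25 2α-acetoxy-4α-hydroxy-5αH-daucan-9-one
Product: 28 2α-acetoxy-4α-hydroxy-5αH-dauc-7-en-9-one, via bis-silyl enol ether 26 (not isolated), via silylated enone 27 (not isolated)
Conditions: Me3SiOTf (2.5 equiv), Et3N, CH2Cl2, 0 °C to rt; crude, Pd(OAc)2 (1.1 equiv), MeCN, rt; then 1 M HCl, THF, 0 °C
Reagents that add atoms: none
Why: Equilibrating soft enolisation gives the more substituted C8=C9 silyl enol ether (the tertiary hydroxyl is silylated as well), and Saegusa–Ito oxidation through a divalent palladium enolate then gives the C7=C8 enone, the only enone possible because C1 carries no hydrogen, before dilute acid frees the C4 hydroxyl.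

Step 18
Reactants: 28 2α-acetoxy-4α-hydroxy-5αH-dauc-7-en-9-one
Product: 31 2α-acetoxy-4α,6α-dihydroxy-5αH-dauc-7-en-9-one, via bis-silyl dienol ether 29 (not isolated), via silyloxy epoxide 30 (not isolated)
Conditions: Me3SiOTf (2.5 equiv), Et3N, CH2Cl2, 0 °C to rt; crude, dimethyldioxirane, acetone/CH2Cl2, −78 to −30 °C; then 1 M HCl, THF, 0 °C
Reagents that add atoms: dimethyldioxirane, CC1(C)OO1
Why: In this vinylogous Rubottom oxidation, equilibrating silylation should give the extended C9=C8–C7=C6 dienol ether (deprotonation at C10 is hindered by the quaternary C1), dimethyldioxirane should epoxidise the terminal C6=C7 bond from the α face, away from the angular C1 methyl and the C4 isopropyl group, and acid opens the epoxide to the γ-hydroxy enone and removes both silyl groups, leaving C6–OH α.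

Step 19
Reactants: 31 2α-acetoxy-4α,6α-dihydroxy-5αH-dauc-7-en-9-one; 32 4-acetoxybenzoic acid
Product: 33 2α-acetoxy-6α-(4-acetoxybenzoyloxy)-4α-hydroxy-5αH-dauc-7-en-9-one
Conditions: DCC, DMAP (cat.), CH2Cl2, 0 °C to rt
Reagents that add atoms: 4-acetoxybenzoic acid (32), CC(=O)Oc1ccc(cc1)C(O)=O
Why: Steglich esterification acylates the secondary allylic C6 hydroxyl with retention, and the tertiary C4 hydroxyl does not compete.

Step 20
Reactants: 33 2α-acetoxy-6α-(4-acetoxybenzoyloxy)-4α-hydroxy-5αH-dauc-7-en-9-one
Product: 34 2α-acetoxy-4α-hydroxy-6α-(4-hydroxybenzoyloxy)-5αH-dauc-7-en-9-one (target CNP0087181.5)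
Conditions: NH4OAc, MeOH/H2O (4:1), rt
Reagents that add atoms: none
Why: Chemoselective solvolysis of the phenolic acetate, whose phenoxide is a far better leaving group than an alkoxide, should proceed under near-neutral conditions and leave the C2 alkyl acetate, the C6 benzoate and the enone intact.

**Compound list**

1 | (1R,4S)-cis-4-acetoxycyclopent-2-en-1-ol | O[C@@H]1C[C@H](OC(C)=O)C=C1 | starting material
2 | (1S,4R)-cis-4-(tert-butyldimethylsilyloxy)cyclopent-2-en-1-yl acetate | CC(C)(C)[Si](C)(C)O[C@@H]1C[C@H](OC(C)=O)C=C1 | intermediate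
3 | (1S,4R)-cis-4-(tert-butyldimethylsilyloxy)cyclopent-2-en-1-ol | CC(C)(C)[Si](C)(C)O[C@@H]1C[C@H](O)C=C1 | intermediate
4 | (R)-4-(tert-butyldimethylsilyloxy)cyclopent-2-en-1-one | CC(C)(C)[Si](C)(C)O[C@@H]1CC(=O)C=C1 | intermediate
5 | (3R,4R)-trans-4-(tert-butyldimethylsilyloxy)-3-methyl-1-(trimethylsilyloxy)cyclopent-1-ene | CC(C)(C)[Si](C)(C)O[C@@H]1CC(O[Si](C)(C)C)=C[C@H]1C | intermediate (not isolated)
6 | (R)-4-(tert-butyldimethylsilyloxy)-3-methylcyclopent-2-en-1-one | CC(C)(C)[Si](C)(C)O[C@@H]1CC(=O)C=C1C | intermediate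
7 | (4R)-2,3-dibromo-4-(tert-butyldimethylsilyloxy)-3-methylcyclopentan-1-one (mixture at the bromine-bearing carbons) | CC(C)(C)[Si](C)(C)O[C@@H]1CC(=O)C(Br)C1(C)Br | intermediate (not isolated)
8 | (R)-2-bromo-4-(tert-butyldimethylsilyloxy)-3-methylcyclopent-2-en-1-one | CC(C)(C)[Si](C)(C)O[C@@H]1CC(=O)C(Br)=C1C | intermediate
9 | isopropylmagnesium chloride | CC(C)[Mg]Cl | starting material
10 | (1R,4R)-2-bromo-4-(tert-butyldimethylsilyloxy)-1-isopropyl-3-methylcyclopent-2-en-1-ol | CC(C)(C)[Si](C)(C)O[C@@H]1C[C@@](O)(C(C)C)C(Br)=C1C | intermediate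
11 | (1R,4R)-2-bromo-4-(tert-butyldimethylsilyloxy)-1-isopropyl-3-methyl-1-(triethylsilyloxy)cyclopent-2-ene | CC(C)(C)[Si](C)(C)O[C@@H]1C[C@@](O[Si](CC)(CC)CC)(C(C)C)C(Br)=C1C | intermediate
12 | succinic anhydride | O=C1CCC(=O)O1 | starting material
13 | C5-lithio ring A unit (cyclopentenyllithium from 11) | CC(C)(C)[Si](C)(C)O[C@@H]1C[C@@](O[Si](CC)(CC)CC)(C(C)C)C([Li])=C1C | intermediate (not isolated)
14 | 4-oxo-4-(ring A unit)butanoic acid | CC(C)(C)[Si](C)(C)O[C@@H]1C[C@@](O[Si](CC)(CC)CC)(C(C)C)C(C(=O)CCC(O)=O)=C1C | intermediate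
15 | methyl 4-oxo-4-(ring A unit)butanoate | CC(C)(C)[Si](C)(C)O[C@@H]1C[C@@](O[Si](CC)(CC)CC)(C(C)C)C(C(=O)CCC(=O)OC)=C1C | intermediate
16 | methyl (4R)-4-hydroxy-4-(ring A unit)butanoate | CC(C)(C)[Si](C)(C)O[C@@H]1C[C@@](O[Si](CC)(CC)CC)(C(C)C)C([C@H](O)CCC(=O)OC)=C1C | intermediate (not isolated)
17 | (5R)-5-(ring A unit)dihydrofuran-2(3H)-one | CC(C)(C)[Si](C)(C)O[C@@H]1C[C@@](O[Si](CC)(CC)CC)(C(C)C)C([C@H]2CCC(=O)O2)=C1C | intermediate
18 | lithium enolate of 17 | CC(C)(C)[Si](C)(C)O[C@@H]1C[C@@](O[Si](CC)(CC)CC)(C(C)C)C([C@H]2CC=C(O[Li])O2)=C1C | intermediate (not isolated)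
19 | (3S,5R)-3-methyl-5-(ring A unit)dihydrofuran-2(3H)-one | CC(C)(C)[Si](C)(C)O[C@@H]1C[C@@](O[Si](CC)(CC)CC)(C(C)C)C([C@H]2C[C@H](C)C(=O)O2)=C1C | intermediate
20 | dimethyltitanocene Cp2TiMe2 | C[Ti](C)(C1C=CC=C1)C1C=CC=C1 | starting material
21 | (2R,4S)-4-methyl-5-methylene-2-(ring A unit)tetrahydrofuran | CC(C)(C)[Si](C)(C)O[C@@H]1C[C@@](O[Si](CC)(CC)CC)(C(C)C)C([C@H]2C[C@H](C)C(=C)O2)=C1C | intermediate
22 | 2α-(tert-butyldimethylsilyloxy)-4α-(triethylsilyloxy)dauc-5-en-9-one | CC(C)(C)[Si](C)(C)O[C@@H]1C[C@@](O[Si](CC)(CC)CC)(C(C)C)C2=CC[C@H](C)C(=O)C[C@]12C | intermediate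
23 | 2α,4α-dihydroxydauc-5-en-9-one | O[C@@H]1C[C@@](O)(C(C)C)C2=CC[C@H](C)C(=O)C[C@]12C | intermediate
24 | 2α-acetoxy-4α-hydroxydauc-5-en-9-one | CC(=O)O[C@@H]1C[C@@](O)(C(C)C)C2=CC[C@H](C)C(=O)C[C@]12C | intermediate
25 | 2α-acetoxy-4α-hydroxy-5αH-daucan-9-one | CC(=O)O[C@@H]1C[C@@](O)(C(C)C)[C@H]2CC[C@H](C)C(=O)C[C@]12C | intermediate
26 | 2α-acetoxy-4α,9-bis(trimethylsilyloxy)-5αH-dauc-8-ene | CC(=O)O[C@@H]1C[C@@](O[Si](C)(C)C)(C(C)C)[C@H]2CCC(C)=C(O[Si](C)(C)C)C[C@]12C | intermediate (not isolated)
27 | 2α-acetoxy-4α-(trimethylsilyloxy)-5αH-dauc-7-en-9-one | CC(=O)O[C@@H]1C[C@@](O[Si](C)(C)C)(C(C)C)[C@H]2CC=C(C)C(=O)C[C@]12C | intermediate (not isolated)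
28 | 2α-acetoxy-4α-hydroxy-5αH-dauc-7-en-9-one | CC(=O)O[C@@H]1C[C@@](O)(C(C)C)[C@H]2CC=C(C)C(=O)C[C@]12C | intermediate
29 | 2α-acetoxy-4α,9-bis(trimethylsilyloxy)-5αH-dauca-6,8-diene | CC(=O)O[C@@H]1C[C@@](O[Si](C)(C)C)(C(C)C)[C@H]2C=CC(C)=C(O[Si](C)(C)C)C[C@]12C | intermediate (not isolated)
30 | 2α-acetoxy-6α,7α-epoxy-4α,9-bis(trimethylsilyloxy)-5αH-dauc-8-ene | CC(=O)O[C@@H]1C[C@@](O[Si](C)(C)C)(C(C)C)[C@H]2[C@@H]3O[C@@H]3C(C)=C(O[Si](C)(C)C)C[C@]12C | intermediate (not isolated)
31 | 2α-acetoxy-4α,6α-dihydroxy-5αH-dauc-7-en-9-one | CC(=O)O[C@@H]1C[C@@](O)(C(C)C)[C@H]2[C@H](O)C=C(C)C(=O)C[C@]12C | intermediate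
32 | 4-acetoxybenzoic acid | CC(=O)Oc1ccc(cc1)C(O)=O | starting material
33 | 2α-acetoxy-6α-(4-acetoxybenzoyloxy)-4α-hydroxy-5αH-dauc-7-en-9-one | CC(=O)O[C@@H]1C[C@@](O)(C(C)C)[C@H]2[C@H](OC(=O)c3ccc(OC(C)=O)cc3)C=C(C)C(=O)C[C@]12C | intermediate
34 | 2α-acetoxy-4α-hydroxy-6α-(4-hydroxybenzoyloxy)-5αH-dauc-7-en-9-one | CC(=O)O[C@@H]1C[C@@](O)(C(C)C)[C@H]2[C@H](OC(=O)c3ccc(O)cc3)C=C(C)C(=O)C[C@]12C | target

**Step count**

Total step count: 20. Longest linear sequence: 20 steps (from 1 to 34).

**Steps most likely to fail**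

Step 13. The exocyclic enol ether may isomerise into the ring, or the allylic C6–O bond may ionise, faster than the crowded [3,3] shift takes place at the temperature required. Fallback, from 21: the rearrangement is run with i-Bu3Al in CH2Cl2 from −78 °C to rt. Aluminium bound to the ring oxygen polarises the C6–O bond so that ring expansion occurs without heating, and the aluminium-bound ketone is reduced in the flask by β-hydride transfer. This should give the C9 carbinol 2α-(tert-butyldimethylsilyloxy)-4α-(triethylsilyloxy)dauc-5-en-9-ol F1 (either C9 epimer). Dess–Martin periodinane (CH2Cl2, NaHCO3) then oxidises F1 to 22, where the route is rejoined.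

Step 18. Silylation may occur toward C10 instead of C6, and the oxidant may approach C6 from the β face, giving poor facial selectivity at the last stereocentre. Fallback, from 28: the same silylation–oxidation sequence is run and its facial preference accepted. If the 6β-alcohol 2α-acetoxy-4α,6β-dihydroxy-5αH-dauc-7-en-9-one F2 predominates, it is coupled with 32 under Mitsunobu conditions (PPh3, diisopropyl azodicarboxylate, THF, 0 °C). This installs the 4-acetoxybenzoate with SN2 inversion at C6 and gives 33 directly, where the route is rejoined.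

Step 8. Proton transfer from the enolisable anhydride to the hindered, strongly basic vinyllithium would return debrominated alkene, and double addition is a lesser risk. Fallback, from 11 by way of 13: transmetalation with ZnCl2 (THF, −78 to 0 °C) gives the cyclopentenylzinc chloride F3. F3 is acylated with methyl 4-chloro-4-oxobutanoate under Pd(PPh3)4 catalysis (zerovalent palladium, Negishi acylation, THF, rt) to give keto ester 15 directly. The route is rejoined at 15 and the esterification step is saved.

Further compounds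
F1 | step 13 | 2α-(tert-butyldimethylsilyloxy)-4α-(triethylsilyloxy)dauc-5-en-9-ol (either C9 epimer) | CC(C)(C)[Si](C)(C)O[C@@H]1C[C@@](O[Si](CC)(CC)CC)(C(C)C)C2=CC[C@H](C)C(O)C[C@]12C
F2 | step 18 | 2α-acetoxy-4α,6β-dihydroxy-5αH-dauc-7-en-9-one | CC(=O)O[C@@H]1C[C@@](O)(C(C)C)[C@H]2[C@@H](O)C=C(C)C(=O)C[C@]12C
F3 | step 8 | C5-(chlorozincio) ring A unit (cyclopentenylzinc chloride) | CC(C)(C)[Si](C)(C)O[C@@H]1C[C@@](O[Si](CC)(CC)CC)(C(C)C)C([Zn]Cl)=C1C
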